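## The problem

Euchrestaflavanone A (14) is (2S)-naringenin carrying two C-bound 3-methylbut-2-enyl (prenyl) groups, one at C8 of ring A and one at C3' of ring B (flavanone numbering: O1, C2, C3, C4 in ring C; C4a, C5–C8, C8a in ring A; primed atoms in ring B). The ring system, the 5,7,4'-oxygenation and the single stereocentre C2 are those of a chiral-pool flavanone, so the real task is two aryl–CH2 bonds at the right carbons. Direct electrophilic prenylation cannot place them: C6 and C8 are both flanked by two oxygens, ring B is less nucleophilic than ring A, and O-alkylation competes. C2 controls nothing elsewhere and is itself fragile, because base or strong acid opens ring C by retro-oxa-Michael reaction to an achiral 2'-hydroxychalcone. Each prenyl alkene ends up ortho to a free phenol (C8 next to O7, C3' next to O4'), so acid closes them to 2,2-dimethylchromans, and hydrogenation or oxidants destroy them; the closing steps must be neutral. The three phenols differ in reactivity (7-OH most acidic, 4'-OH ordinary, 5-OH chelated to the C4 carbonyl), and this order must be used to address them one at a time. A rearrangement strategy is possible because both target carbons are sigmatropically linked to a phenolic oxygen: C8 is para to O5 (two consecutive [3,3] shifts via C6), C3' is ortho to O4' (one [3,3] shift), and O5 sits beside the C4 carbonyl where a lanthanide can chelate.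

## Retrosynthesis

**14 ⇒ 13 (O7–acyl bond).** The last bond cut is the ester bond of a 7-O-acetate. An acetate is preferred to an acetal, benzyl or silyl group because its removal needs no acid (chroman closure), no hydrogen (alkene reduction) and no fluoride or strong base (opening of ring C). Compound 13 has the full carbon skeleton; the forward reaction is a near-neutral solvolysis of an activated aryl ester.

**13 ⇒ 8 (C8–CH2 and C3'–CH2 bonds, key disconnection).** Both aryl–carbon bonds are cut together and each prenyl group is returned to the oxygen from which a pericyclic path leads to its carbon.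
- The C8 group goes back to O5 as a linear prenyl ether (Claisen then Cope, two allylic inversions).
- The C3' group goes back to O4' as a branched 1,1-dimethylallyl ether (one inversion).

This is better than direct C-prenylation (regioisomer mixtures) and better than a Claisen shift from O7, which has two open ortho positions (C6 and C8). Cutting one bond at a time would add protecting-group steps. Precursor 8 has no aryl–prenyl bond; it is naringenin (1) with three different groups on its three oxygens. The forward reaction must run two different rearrangements in one flask without ionising the tertiary ether or cleaving the acetate.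

**8 ⇒ 6 + 7 (O5–CH2 bond).** The prenyl ether at O5 is cut to the chelated phenol 6 and prenol (7). It is installed last because the 5-OH is the least reactive phenol and is addressed cleanly only when O7 and O4' are capped. A Mitsunobu reaction is preferred to an allylic halide and base: it is base-free, gives no C-alkylation or allylic transposition, and does not endanger C2.

**6 ⇒ 5 (alkene from alkyne).** A tertiary allyl aryl ether cannot be made by SN2 chemistry, and cationic allylation gives the linear ether or C-alkylation. The alkyne 5 is the standard latent form; the forward step is a semi-hydrogenation that must stop at the alkene.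

**5 ⇒ 2 + 3 (O4'–C bond).** The propargylic ether is cut to 7-O-acetylnaringenin (2) and 2-methylbut-3-yn-2-ol (3), activated in the flask as its trifluoroacetate 4. Copper catalysis delivers the phenoxide to the tertiary carbon. The forward step must distinguish 4'-OH from the chelated 5-OH and keep the acetate on O7 during a short exposure to an amidine base.

**2 ⇒ 1 (O7–acyl bond).** The acetate is cut to (2S)-naringenin (1). The forward reaction relies on the 7-OH being the most acidic phenol and must stop at the monoacetate.

## Roads not taken

**Alternative 1:** Ring C is cut at C4a–C4, C3–C4 and O1–C2 into iodophenol A2, carbon monoxide and aryl acetylene A3. In the forward direction PdCl2(PPh3)2 with diethylamine under CO would give an ynone by carbonylative coupling, and the phenol would close onto it to give flavone A1.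
- Merits: three bonds and ring C form in one operation from two fragments. The prenyl positions are fixed by the building blocks, which is more secure regiochemically than any rearrangement, and analogues are easy to vary. In convergence and modularity this road is better than the chosen one.
- Weak points: A1 is a flavone, so C2 is planar. The stereocentre would have to be made afterwards by enantioselective 1,4-reduction of the C2=C3 bond beside two trisubstituted alkenes, without reducing the C4 ketone. A2 and A3 each need their own site-selective C-prenylation, so the regiochemical problem is moved, not solved. Three methoxymethyl ethers must be removed with acid next to ortho-prenyl phenols. Five-membered (aurone-type) closure can compete.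
- Comparison: the chosen plan buys rings, oxygenation and C2 with 1, needs six steps, and deprotects under neutral conditions.

**Alternative 2:** The C2–C3 bond is cut, leading back to diazoketone A5, in which ring B is attached as a benzyl ether to the ring A phenol. A rhodium carbene made with Rh2(OAc)4 or a chiral Rh2(O2CR)4 analogue would insert into one benzylic O–CH2 hydrogen, close ring C and set C2, giving the tris-silyl ether A4.
- Merits: C2 is set by the catalyst, so either enantiomer is accessible and the route does not depend on the optical purity of a purchased flavanone. This is a real advantage over the chosen plan, which must preserve a base-labile stereocentre through six steps.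
- Weak points: an acceptor-only carbene from a diazomethyl ketone is highly electrophilic and poorly selective. The ether oxygen is placed to form a five-membered oxonium ylide, and a Stevens [1,2]-benzyl shift would then give a 2-benzylbenzofuranone. The two electron-rich prenyl alkenes invite cyclopropanation, and Buchner-type addition to the arene is possible. Insertion through a six-membered transition state is less favoured than the usual five-membered mode, and enantiocontrol with such carbenes is modest. Three silyl ethers must then be removed with fluoride, which is basic enough to threaten ring C.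
- Comparison: the pericyclic key step of the chosen plan cannot react with the alkenes at all.

**Alternative 3:** Ring A is cut at C4a–C5, leading back to dihydropyranone A7, which carries a prenylated β-keto ester side chain on the carbon that becomes C8a. Mild base (DBU or Mg(OMe)2) would deprotonate the side chain, C4a would attack the ester in an intramolecular Claisen condensation, and enolisation would aromatise ring A to give A6.
- Merits: the C8 prenyl group is installed on sp3 carbon before ring A exists, so no C6 isomer can form, and the 5,7-diol emerges unprotected. In regiochemical certainty at C8 this road is better than the chosen plan, which depends on a Cope shift outrunning tautomerisation.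
- Weak points: A7 needs an enantioselective construction of the 2-aryl-dihydropyranone and a labile 1,3-dicarbonyl chain alkylated at the right carbon. Base can open the dihydropyranone by retro-oxa-Michael reaction and racemise C2, and O-acylation and aldol modes compete with the desired C-acylation. The 4'-methoxymethyl group still has to be removed with acid beside two ortho-prenyl phenols. The step count is several times that of the chosen plan.
- Comparison: the chosen plan answers with step economy, an intact purchased ring system, and a key step whose two components are each established on this substrate class.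

Key step: step 5

## Route

Assumptions: (2S)-naringenin (1) is bought as the single enantiomer and its enantiomeric purity is checked before use, since material made by hydrolysis of naringin can be partly racemic. Eu(fod)3 denotes Eu(C10H10F7O2)3, europium tris(6,6,7,7,8,8,8-heptafluoro-2,2-dimethyloctane-3,5-dionate), a complex of trivalent europium. Enantiomeric purity should be re-checked at 2, 8 and 14.

Step 1
Reactants: 1 (2S)-naringenin [(2S)-5,7-dihydroxy-2-(4-hydroxyphenyl)chroman-4-one]
Product: 2 (2S)-7-O-acetylnaringenin [(2S)-5-hydroxy-2-(4-hydroxyphenyl)-4-oxochroman-7-yl acetate]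
Conditions: Ac2O (1.05 equiv), pyridine, THF, −10 to 0 °C
Reagents that add atoms: acetic anhydride, CC(=O)OC(C)=O
Why: Site-selective O-acylation: the 7-OH, para to the C4 carbonyl, is the most acidic phenol and reacts first, the chelated 5-OH is inert, and limiting anhydride at low temperature should hold the reaction at the monoacetate (minor 7,4'-diacetate is separable). The cold, weakly basic medium leaves C2 untouched.

Step 2
Reactants: 2 (2S)-7-O-acetylnaringenin; 3 2-methylbut-3-yn-2-ol
Product: 5 (2S)-7-O-acetyl-4'-O-(2-methylbut-3-yn-2-yl)naringenin, via 2-methylbut-3-yn-2-yl trifluoroacetate 4 (not isolated)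
Conditions: 3, (CF3CO)2O, DBU, MeCN, −5 °C; then 2, DBU, CuCl2·2H2O (1 mol%), MeCN, −5 to 0 °C
Reagents that add atoms: trifluoroacetic anhydride, O=C(OC(=O)C(F)(F)F)C(F)(F)F (adds the trifluoroacetyl group of intermediate 4; no atom of it remains in 5)
Why: Copper-catalysed propargylic substitution: divalent copper is reduced in the flask to monovalent copper, whose acetylide of 4 ionises to a copper allenylidene that the 4'-phenoxide captures at the tertiary carbon. The chelated 5-OH is too poor a nucleophile to compete, as in the 4-selective alkylation of 2,4-dihydroxyaryl ketones. Low temperature and short reaction time are chosen to outrun acetyl transfer from O7 and base-induced opening of ring C.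

Step 3
Reactants: 5 (2S)-7-O-acetyl-4'-O-(2-methylbut-3-yn-2-yl)naringenin
Product: 6 (2S)-7-O-acetyl-4'-O-(2-methylbut-3-en-2-yl)naringenin
Conditions: H2 (1 atm), 5% Pd/CaCO3 poisoned with Pb(OAc)2, quinoline, EtOAc, rt
Reagents that add atoms: none
Why: Lindlar semi-hydrogenation of a terminal alkyne stops at the alkene. The aryl ketone, the aryl acetate and the benzylic C2–O bond are inert under these conditions, and the ester solvent avoids transesterification of the acetate.

Step 4
Reactants: 6 (2S)-7-O-acetyl-4'-O-(2-methylbut-3-en-2-yl)naringenin; 7 prenol (3-methylbut-2-en-1-ol)
Product: 8 (2S)-7-O-acetyl-5-O-(3-methylbut-2-enyl)-4'-O-(2-methylbut-3-en-2-yl)naringenin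
Conditions: PPh3, DIAD, THF, 0 °C to rt
Reagents that add atoms: none
Why: Mitsunobu etherification: with O7 and O4' capped, the chelated 5-OH is the only acidic group, it protonates the PPh3–DIAD betaine, and its phenoxide displaces the primary prenyloxyphosphonium ion by SN2 without allylic transposition. The medium is essentially neutral and at or below room temperature, so the acetate, the thermally labile tertiary allyl ether and C2 are preserved.

Step 5
Reactants: 8 (2S)-7-O-acetyl-5-O-(3-methylbut-2-enyl)-4'-O-(2-methylbut-3-en-2-yl)naringenin
Product: 13 (2S)-7-O-acetyl-8,3'-diprenylnaringenin (7-O-acetyl euchrestaflavanone A), via C6 reverse-prenyl ortho-dienone 9 (not isolated), via C8 prenyl para-dienone 10 (not isolated), via 8-prenyl tertiary allyl ether 11 (not isolated), via ring B ortho-dienone 12 (not isolated)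
Conditions: Eu(fod)3 (15 mol%), PhCl (degassed), 60 °C then 110 °C, Ar
Reagents that add atoms: none
Why: Trivalent europium chelates the C4 carbonyl and the O5 ether oxygen, weakens the O5–CH2 bond and triggers an aromatic Claisen [3,3] shift of the prenyl group to C6 (the other ortho carbon, C4a, is a ring-fusion atom), giving the reverse-prenylated ortho-dienone 9. In 9 the crowded 1,1-dimethylallyl group on sp3 C6 forms a 1,5-diene with C7=C8, and a Cope [3,3] shift passes it to C8 with a second allylic inversion, so a normal prenyl group arrives there (para-dienone 10); enolisation then restores ring A with its chelated 5-OH in 11. The closest known reactions are the Eu(fod)3-promoted para-Claisen–Cope rearrangement of 7-O-acylated 5-O-prenylflavanones and the classical ortho-Claisen rearrangement of aryl 1,1-dimethylallyl ethers; here the two are run in one flask. At the higher temperature the tertiary ether on ring B undergoes its own [3,3] shift through a chair transition state to ortho-dienone 12, which tautomerises to the 3'-prenyl-4'-phenol of 13; the single inversion turns the branched O-allyl group into a linear C-prenyl group, and the gem-dimethyl carbinol carbon lowers the barrier. No ring is closed and no lasting stereocentre is created: the sp3 carbons C6 in 9, C8 in 10 and C3' in 12 are erased by the next shift or tautomerisation, and C2 is a spectator under neutral aprotic conditions. The step needs site selectivity (C8 not C6, C3' without 1,3-scrambling) and chemoselectivity (no chroman formation, no loss of the tertiary ether), and the substrate provides them: the oxygen of origin and the allyl isomer on it fix each terminus, C3' and C5' are equivalent, the 7-O-acetyl group removes the phenol that could relay a proton to tautomerise 9 before the Cope shift or add to the C8 prenyl alkene, and the lanthanide diketonate is too weak a Lewis acid to ionise the ring B ether.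

Step 6
Reactants: 13 (2S)-7-O-acetyl-8,3'-diprenylnaringenin
Product: 14 euchrestaflavanone A [(2S)-5,7-dihydroxy-2-[4-hydroxy-3-(3-methylbut-2-enyl)phenyl]-8-(3-methylbut-2-enyl)chroman-4-one]
Conditions: NH4OAc (excess), MeOH/H2O (4:1), rt
Reagents that add atoms: none
Why: Solvolysis of an activated aryl acetate (the leaving group is the acidic 7-phenoxide, para to the carbonyl) promoted by ammonium acetate at near-neutral pH. The conditions supply neither the acid that would close the ortho-prenylphenols to chromans nor the base that would open ring C and racemise C2.

## Compound list

1 | (2S)-naringenin | O=C1C[C@@H](c2ccc(O)cc2)Oc2cc(O)cc(O)c21 | starting material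
2 | (2S)-7-O-acetylnaringenin | Oc1ccc([C@@H]2CC(=O)c3c(O)cc(OC(C)=O)cc3O2)cc1 | intermediate
3 | 2-methylbut-3-yn-2-ol | CC(C)(O)C#C | starting material
4 | 2-methylbut-3-yn-2-yl trifluoroacetate | C#CC(C)(C)OC(=O)C(F)(F)F | intermediate (not isolated)
5 | (2S)-7-O-acetyl-4'-O-(2-methylbut-3-yn-2-yl)naringenin | C#CC(C)(C)Oc1ccc([C@@H]2CC(=O)c3c(O)cc(OC(C)=O)cc3O2)cc1 | intermediate
6 | (2S)-7-O-acetyl-4'-O-(2-methylbut-3-en-2-yl)naringenin | C=CC(C)(C)Oc1ccc([C@@H]2CC(=O)c3c(O)cc(OC(C)=O)cc3O2)cc1 | intermediate
7 | prenol (3-methylbut-2-en-1-ol) | CC(C)=CCO | starting material
8 | (2S)-7-O-acetyl-5-O-(3-methylbut-2-enyl)-4'-O-(2-methylbut-3-en-2-yl)naringenin | C=CC(C)(C)Oc1ccc([C@@H]2CC(=O)c3c(OCC=C(C)C)cc(OC(C)=O)cc3O2)cc1 | intermediate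
9 | ring A ortho-dienone: C5 ketone, sp3 C6 bearing H and the 2-methylbut-3-en-2-yl group (either configuration), C7=C8 and C4a=C8a double bonds, (2S) | C=CC(C)(C)C1C(=O)C2=C(O[C@H](c3ccc(OC(C)(C)C=C)cc3)CC2=O)C=C1OC(C)=O | intermediate (not isolated)
10 | ring A para-dienone: C5 ketone, C6=C7 and C4a=C8a double bonds, sp3 C8 bearing H and the prenyl group (either configuration), (2S) | CC(C)=CCC1C(OC(C)=O)=CC(=O)C2=C1O[C@H](c1ccc(OC(C)(C)C=C)cc1)CC2=O | intermediate (not isolated)
11 | (2S)-7-O-acetyl-8-prenyl-4'-O-(2-methylbut-3-en-2-yl)naringenin | C=CC(C)(C)Oc1ccc([C@@H]2CC(=O)c3c(O)cc(OC(C)=O)c(CC=C(C)C)c3O2)cc1 | intermediate (not isolated)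
12 | ring B ortho-dienone: C4' ketone, sp3 C3' bearing H and the prenyl group (either configuration), C1'=C2' and C5'=C6' double bonds, ring A as in 13, (2S) | CC(C)=CCC1C=C([C@@H]2CC(=O)c3c(O)cc(OC(C)=O)c(CC=C(C)C)c3O2)C=CC1=O | intermediate (not isolated)
13 | (2S)-7-O-acetyl-8,3'-diprenylnaringenin (7-O-acetyl euchrestaflavanone A) | CC(C)=CCc1cc([C@@H]2CC(=O)c3c(O)cc(OC(C)=O)c(CC=C(C)C)c3O2)ccc1O | intermediate
14 | euchrestaflavanone A | CC(C)=CCc1cc([C@@H]2CC(=O)c3c(O)cc(O)c(CC=C(C)C)c3O2)ccc1O | target

## Step count and risks

Total steps: 6. Longest linear sequence: 6 steps (from 1).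

**Step 5 (key step).**
- What may go wrong: tautomerisation of the C6 dienone before the Cope shift, which would leave a reverse-prenyl group at C6; Lewis-acid ionisation of the tertiary ether on ring B before its [3,3] shift, with loss or 1,3-scrambling of the allyl group; or a mismatch of the temperatures the two rearrangements need, so that the ring A product is heated too long.
- Fallback: decouple the two shifts. Setting out from 6, the ring B rearrangement is run alone by heating in toluene (thermal aromatic Claisen rearrangement) to give (2S)-7-O-acetyl-3'-prenylnaringenin F1. Its 4'-OH is acetylated (Ac2O, pyridine, 0 °C; the chelated 5-OH does not react) to give (2S)-7,4'-di-O-acetyl-3'-prenylnaringenin F2. Mitsunobu reaction with 7 (PPh3, DIAD, THF) gives (2S)-7,4'-di-O-acetyl-5-O-prenyl-3'-prenylnaringenin F3. Eu(fod)3 in CHCl3 at 60 °C then has only the para-Claisen–Cope shift to perform, on the 7,4'-diacetate pattern for which it is established, and gives (2S)-7,4'-di-O-acetyl euchrestaflavanone A F4. NH4OAc in aqueous MeOH removes both acetates and the route is rejoined at 14.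

**Step 2.**
- What may go wrong: intermolecular acetyl transfer from the activated 7-O-acetate to the 4'-phenoxide under DBU, and erosion of enantiomeric purity at C2 through reversible base-induced opening of ring C.
- Fallback: setting out from 2, the tertiary allyl ether is installed directly by a Tsuji–Trost O-allylation with tert-butyl 2-methylbut-3-en-2-yl carbonate and Pd(PPh3)4 (zerovalent palladium) in THF at 0 °C. No external base is added: the tert-butoxide released on ionisation is quenched by the phenol, and the phenoxide is consumed at the more substituted allyl terminus as it forms. This rejoins the route at 6, bypasses the alkyne 5 and step 3, and makes no new compound.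

**Step 1.**
- What may go wrong: incomplete discrimination between the 7- and 4'-hydroxyls, giving over-acetylation or a mixture of monoacetates.
- Fallback: a silyl relay that uses the opposite, well-understood selectivity. Setting out from 1, TBSCl and imidazole in DMF silylate both non-chelated phenols to give (2S)-7,4'-bis-O-(tert-butyldimethylsilyl)naringenin F5. Brief K2CO3 in MeOH at −10 °C cleaves only the more labile silyl ether of the acidic 7-phenol to give (2S)-4'-O-(tert-butyldimethylsilyl)naringenin F6. Ac2O and pyridine acetylate the now unique free 7-OH to give (2S)-7-O-acetyl-4'-O-(tert-butyldimethylsilyl)naringenin F7. HF·pyridine in THF removes the silyl group without touching the acetate and the route is rejoined at 2.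

**Step 6.**
- What may go wrong: slow solvolysis, tempting harsher conditions under which ring C can open and C2 racemise.
- Fallback: enzymatic alcoholysis. Setting out from 13, a lipase (Pseudomonas cepacia lipase) with n-butanol in THF transfers the acetyl group to the alcohol at neutral pH and rejoins the route at 14 without any new compound.

## Further compounds

F1 | step 5 | (2S)-7-O-acetyl-3'-prenylnaringenin | CC(C)=CCc1cc([C@@H]2CC(=O)c3c(O)cc(OC(C)=O)cc3O2)ccc1O
F2 | step 5 | (2S)-7,4'-di-O-acetyl-3'-prenylnaringenin | CC(C)=CCc1cc([C@@H]2CC(=O)c3c(O)cc(OC(C)=O)cc3O2)ccc1OC(C)=O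
F3 | step 5 | (2S)-7,4'-di-O-acetyl-5-O-prenyl-3'-prenylnaringenin | CC(C)=CCc1cc([C@@H]2CC(=O)c3c(OCC=C(C)C)cc(OC(C)=O)cc3O2)ccc1OC(C)=O
F4 | step 5 | (2S)-7,4'-di-O-acetyl euchrestaflavanone A | CC(C)=CCc1cc([C@@H]2CC(=O)c3c(O)cc(OC(C)=O)c(CC=C(C)C)c3O2)ccc1OC(C)=O
F0 | step 2 | none | none
F5 | step 1 | (2S)-7,4'-bis-O-(tert-butyldimethylsilyl)naringenin | CC(C)(C)[Si](C)(C)Oc1ccc([C@@H]2CC(=O)c3c(O)cc(O[Si](C)(C)C(C)(C)C)cc3O2)cc1
F6 | step 1 | (2S)-4'-O-(tert-butyldimethylsilyl)naringenin | CC(C)(C)[Si](C)(C)Oc1ccc([C@@H]2CC(=O)c3c(O)cc(O)cc3O2)cc1
F7 | step 1 | (2S)-7-O-acetyl-4'-O-(tert-butyldimethylsilyl)naringenin | CC(C)(C)[Si](C)(C)Oc1ccc([C@@H]2CC(=O)c3c(O)cc(OC(C)=O)cc3O2)cc1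
F0 | step 6 | none | none
A1 | alternative 1 | 5,7,4'-tris(methoxymethoxy)-8,3'-diprenylflavone | CC(C)=CCc1cc(-c2cc(=O)c3c(OCOC)cc(OCOC)c(CC=C(C)C)c3o2)ccc1OCOC
A2 | alternative 1 | 2-iodo-3,5-bis(methoxymethoxy)-6-(3-methylbut-2-enyl)phenol | COCOc1cc(OCOC)c(CC=C(C)C)c(O)c1I
A3 | alternative 1 | 4-ethynyl-1-(methoxymethoxy)-2-(3-methylbut-2-enyl)benzene | C#Cc1ccc(OCOC)c(CC=C(C)C)c1
A4 | alternative 2 | (2S)-5,7,4'-tris-O-(tert-butyldimethylsilyl) euchrestaflavanone A | CC(C)=CCc1cc([C@@H]2CC(=O)c3c(O[Si](C)(C)C(C)(C)C)cc(O[Si](C)(C)C(C)(C)C)c(CC=C(C)C)c3O2)ccc1O[Si](C)(C)C(C)(C)C
A5 | alternative 2 | 2-diazo-1-[2-[4-(tert-butyldimethylsilyloxy)-3-prenylbenzyloxy]-4,6-bis(tert-butyldimethylsilyloxy)-3-prenylphenyl]ethanone | [N-]=[N+]=CC(=O)c1c(O[Si](C)(C)C(C)(C)C)cc(O[Si](C)(C)C(C)(C)C)c(CC=C(C)C)c1OCc1ccc(O[Si](C)(C)C(C)(C)C)c(CC=C(C)C)c1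
A6 | alternative 3 | (2S)-4'-O-methoxymethyl euchrestaflavanone A | CC(C)=CCc1cc([C@@H]2CC(=O)c3c(O)cc(O)c(CC=C(C)C)c3O2)ccc1OCOC
A7 | alternative 3 | methyl 4-[(2S)-2-[4-(methoxymethoxy)-3-prenylphenyl]-4-oxo-2,3-dihydropyran-6-yl]-7-methyl-3-oxooct-6-enoate (either configuration at C4 of the chain) | COC(=O)CC(=O)C(CC=C(C)C)C1=CC(=O)C[C@@H](c2ccc(OCOC)c(CC=C(C)C)c2)O1
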